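## Analysis of the target

The target (29) is a 1-aryl-1,2-dihydronaphthalene lignan. Ring A (C4a, C5–C8, C8a) carries OMe on C6 and C8, OH on C7 and H on C5. It is fused to the partly saturated ring B (C1–C4, C4a, C8a), and C1 bears ring C, a 4-hydroxy-3,5-dimethoxyphenyl group. There are two stereocentres, C1 (S; H, ring C, C8a, C2) and C2 (S; H, CH3, C1, C3). They are adjacent, and the ring C aryl group and the C2 methyl are cis on ring B. The rest of ring B is a trisubstituted styrene-type alkene, C3(CH3)=C4, conjugated to ring A. Sensitive features are the two hindered, easily oxidised 2,6-dimethoxyphenols, the doubly benzylic C1–H, and the dihydronaphthalene, which can aromatise on oxidation or shift its double bond toward C2 in strong acid. The synthesis is hard for two reasons. The cis C1/C2 pair must be set absolutely in a hydrocarbon region with no polar handle. The two arenes are nearly the same trioxygenated ring, yet ring A must be joined twice (at C8a, ortho to a methoxy group, and at C4a, para to the C7 hydroxyl) and ring C once. The strategy reads C1 and C2 as the two carbons of a former (Z)-styrene of ring C. Ring A (through C8a) and the C2 methyl are then two groups added anti across that alkene, and the boron left on C2 is the point from which C3 and C4 are grown.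

## Retrosynthetic reasoning

**C4–C4a and C3=C4 (29 from 27).** The last bonds formed are C4–C4a and the alkene, by acid cyclodehydration of the C4 aldehyde in 27. This cut is chosen because C4a is para to the C7 hydroxyl, the carbon at which a free 2,6-dimethoxyphenol takes carbon electrophiles. Ring C is attached through its own para carbon and offers only carbons meta to its hydroxyl. The argument holds only for the free phenol. In an ether the central alkoxy group of a 1,2,3-trioxygenated ring is twisted out of plane and donates poorly, and the ortho carbons of ring C (ortho and para to methoxy groups) would then be the better nucleophiles. The forward step must therefore meet a free ring A phenol, and it closes ring B and forms the alkene without touching C1 or C2.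

**Phenol protection (27 from 26).** Both phenols are carried as benzyl ethers and released by hydrogenolysis at the aldehyde stage. Acetal-type groups would need the same acid that triggers the cyclisation, so the still-etherified ring A would compete poorly with ring C. Benzyl ethers leave under neutral conditions, before the alkene exists, and tolerate organolithiums, palladium and peroxide.

**C3–C4 and C2–C3 (26 from 22 from 19).** The two remaining ring B carbons are inserted one at a time into the carbon–boron bond. The carbenoid from 23 supplies C4 at the aldehyde oxidation level, and the carbenoid from 20 supplies C3 with its methyl. Each 1,2-metallate shift proceeds with retention at the migrating carbon, so C2 passes through unchanged. C3 forms as a mixture, which does not matter because it becomes trigonal.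

**C1–C8a and C2–CH3 (19 from 9, 17 and 16).** This is the key disconnection. Cutting both bonds returns an achiral (Z)-alkenylboron compound 9, methyllithium 17 and the ring A triflate 16. All stereochemistry is created in one catalytic step, and the C1–C8a bond is made by cross-coupling, independent of arene electronics. The forward reaction must select one alkene face, add the two carbon groups strictly anti, and follow the conjunctive pathway instead of direct cross-coupling. The boron ligand is the rigid diol 7 and not a simpler glycol. β-Substituted alkenyl borates of simple glycol esters tend to transfer the alkenyl group directly to palladium, and the acenaphthene-derived diol is the ligand known to suppress this.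

**Alkenylboron fragment (9 from 5 and 7; 5 from 3; 3 from 1 and 2; 7 from 6).** The (Z)-C=C–B unit comes from trans-hydroboration of the terminal alkyne 5, followed by exchange of the boron ligand for 7. The alkyne comes from aldehyde 3 by one-carbon homologation with 4, and 3 from syringaldehyde 1 and 2. Diol 7 is made in one step from 6.

**Ring A triflate (16 from 15 from 12 from 11 from 10 and 2).** The triflate oxygen must sit ortho to a methoxy group and meta to the protected hydroxyl. That carbon is where a 1,2,3-trialkoxybenzene is brominated, so 11 is brominated to 12, and the bromide is converted to phenol 15 through a boronate. Directed lithiation of 11 is avoided because the benzyl ether has acidic benzylic hydrogens.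

## Alternatives that were turned down

**Alternative 1: donor–acceptor cyclopropane opened by ring A, then acylation.**
- Disconnection: C1–C8a and C4–C4a.
- Forward key step: a strong Brønsted acid in a fluorinated alcohol lets arene A3 open cyclopropane diester A2 at the benzylic carbon with inversion. A dehydrating sulfonic acid medium then acylates C4a with one ester to give keto ester A1.
- For: it is metal-free and cheap, forms two C–C bonds and ring B in one pot, and transfers the cyclopropane configuration stereospecifically to C1. On cost and scalability it is stronger than the chosen route.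
- Against:
  - C4a in this substrate is para to a sulfonate ester and meta to both methoxy groups, so it is deactivated. The ortho carbons of ring C are better nucleophiles for the acylation, and the free-phenol lever is unavailable because the sulfonates are needed to survive the acid.
  - Ionising conditions with an aryl donor risk an open benzylic cation and erosion of configuration at C1.
  - A1 is at the wrong oxidation level. The C3 ester must be reduced to a methyl, the C4 ketone converted to the alkene, and two mesylates removed, which is at least six further steps.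
  - A2 itself needs an asymmetric cyclopropanation.
- Comparison: the chosen route uses more expensive catalysts, but C3 arrives with its methyl, four steps follow the key step, and the ring-selection problem can be solved by freeing the ring A phenol.

**Alternative 2: anodic decarboxylation with ring expansion of an indane.**
- Disconnection: C4–C4a by a 1,2-aryl shift, together with the C3=C4 alkene.
- Forward key step: oxidation of acid A5 at an anode removes the carboxyl carbon. Ring A migrates from the quaternary carbon to the exocyclic carbon, and the ring-expanded tertiary cation loses a C4 proton to give A4, the doubly protected target.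
- For: the migrating ring is fixed by constitution, so there is no ring A/ring C ambiguity, and A4 is one deprotection from the target. On both points it is stronger than the chosen route.
- Against:
  - Two trialkoxyarenes and the diarylmethine C–H are oxidised at lower potential than a carboxylate, so arene oxidation is expected to precede decarboxylation.
  - The primary radical can dimerise or abstract hydrogen before it is oxidised or rearranges.
  - The tertiary cation can lose a proton from C2, erasing that stereocentre, or from the methyl.
  - A5 contains three contiguous stereocentres, including a quaternary carbon that is then destroyed, and making it is longer than the whole chosen route.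
- Comparison: the chosen route builds only the two stereocentres that survive, from flat precursors reached in three or four steps.

**Alternative 3: photoenol ortho-quinodimethane Diels–Alder.**
- Disconnection: C1–C2 and C3–C4.
- Forward key step: irradiation of aldehyde A7 gives a hydroxy-ortho-quinodimethane, which adds dienophile A8 on a chiral titanium diolate template to give the all-cis adduct A6.
- For: it is the most convergent ring construction, creates four stereocentres at once, and fixes the ring A/ring C assignment because C4 is already on C4a. On convergence and ring assignment it is stronger than the chosen route.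
- Against:
  - A8 is a β-substituted (Z)-enoate, a sluggish dienophile with one-point binding to the template.
  - A8 can isomerise to the E form under irradiation, and the C1/C2 cis relationship depends on its geometry.
  - The dienol carries a bulky aryl group at its terminus, and the all-cis adduct is congested.
  - The C3 ester of A6 must be reduced to a methyl (three steps), followed by dehydration and deprotection. A7 itself needs about five steps.
- Comparison: the chosen route takes its relative configuration from a ground-state alkene geometry that does not equilibrate under the reaction conditions, and brings C3 with its methyl already in place.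

Key step: step 9

Remarks on the chemistry:
- Lignan numbering (C1–C8a, rings A, B, C) is used for positions.
- The carbon that becomes C3 is formed without control in step 10 and is drawn without configuration in compounds 21 to 28.
- The antipode of the bisphosphine in step 9 is the one that leads to (1S,2S)-19. Which antipode this is must be fixed by correlation on the first run.

## Route

Step 1
Reactants: 1 syringaldehyde; 2 benzyl bromide
Product: 3 4-(benzyloxy)-3,5-dimethoxybenzaldehyde
Conditions: BnBr, K2CO3, DMF, 60 °C
Reagents that add atoms: benzyl bromide (2), BrCc1ccccc1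
Why: Williamson ether synthesis; the para-formyl phenol is acidic and its phenoxide, although flanked by two methoxy groups, should be alkylated cleanly by the unhindered benzylic halide.

Step 2
Reactants: 3 4-(benzyloxy)-3,5-dimethoxybenzaldehyde; 4 dimethyl (1-diazo-2-oxopropyl)phosphonate
Product: 5 2-(benzyloxy)-5-ethynyl-1,3-dimethoxybenzene
Conditions: 4, K2CO3, MeOH, 0 °C to rt
Reagents that add atoms: dimethyl (1-diazo-2-oxopropyl)phosphonate (4), CC(=O)C(=[N+]=[N-])P(=O)(OC)OC (supplies the terminal alkyne carbon, later C2)
Why: Seyferth–Gilbert homologation in the Ohira–Bestmann variant; the non-enolisable aryl aldehyde should give the terminal alkyne under mild carbonate conditions that leave the ethers alone.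

Step 3
Reactants: 6 acenaphthoquinone
Product: 7 cis-1,2-dimethyl-1,2-dihydroacenaphthylene-1,2-diol (meso)
Conditions: AlMe3 (3 equiv), toluene, 0 °C to rt; aq. HCl work-up; recrystallisation
Reagents that add atoms: trimethylaluminium, C[Al](C)C
Why: Double 1,2-addition of methyl to the 1,2-diketone; the second methyl is expected to enter anti to the bulky aluminium alkoxide on the neighbouring carbon, which places both hydroxyls cis, and the meso diol is purified by crystallisation.

Step 4
Reactants: 5 2-(benzyloxy)-5-ethynyl-1,3-dimethoxybenzene; 7 cis-1,2-dimethyl-1,2-dihydroacenaphthylene-1,2-diol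
Product: 9 (Z)-2-[4-(benzyloxy)-3,5-dimethoxyphenyl]ethenylboronic acid cis-1,2-dimethylacenaphthylene-1,2-diyl ester, via alkenyl catechol boronate 8 (not isolated)
Conditions: catecholborane, [Rh(cod)Cl]2 (1.5 mol%), P(i-Pr)3 (6 mol%), Et3N, cyclohexane, rt; then 7, rt
Reagents that add atoms: catecholborane, B1Oc2ccccc2O1 (supplies boron); diol 7, C[C@]1(O)[C@@](C)(O)c2cccc3cccc1c23
Why: Rhodium-catalysed trans-hydroboration of a terminal alkyne through a rhodium vinylidene places boron cis to the aryl group, which sets the Z geometry; the labile catechol ester then undergoes boronic ester exchange with the rigid tertiary cis-diol.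

Step 5
Reactants: 10 2,6-dimethoxyphenol; 2 benzyl bromide
Product: 11 2-(benzyloxy)-1,3-dimethoxybenzene
Conditions: BnBr, K2CO3, DMF, 60 °C
Reagents that add atoms: benzyl bromide (2), BrCc1ccccc1
Why: Williamson ether synthesis on a phenol whose only nucleophilic site under carbonate is oxygen.

Step 6
Reactants: 11 2-(benzyloxy)-1,3-dimethoxybenzene
Product: 12 3-(benzyloxy)-1-bromo-2,4-dimethoxybenzene
Conditions: NBS (1.0 equiv), MeCN, 0 °C to rt
Reagents that add atoms: N-bromosuccinimide, O=C1CCC(=O)N1Br
Why: Electrophilic aromatic bromination; a 1,2,3-trialkoxybenzene reacts at the carbon ortho to one outer methoxy group and para to the other, because the twisted central alkoxy group activates its own para carbon only weakly.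

Step 7
Reactants: 12 3-(benzyloxy)-1-bromo-2,4-dimethoxybenzene
Product: 15 3-(benzyloxy)-2,4-dimethoxyphenol, via aryllithium 13 (not isolated), via dimethyl arylboronate 14 (not isolated)
Conditions: n-BuLi, THF, −78 °C; B(OMe)3, −78 °C to rt; H2O2 (30%), NaOH aq, 0 °C
Reagents that add atoms: hydrogen peroxide, OO (the phenol oxygen); trimethyl borate, COB(OC)OC (boron of 14 only)
Why: Bromine–lithium exchange at −78 °C is faster than benzylic deprotonation; borylation and peroxide oxidation (1,2-shift of aryl from boron to oxygen) then replace bromine by hydroxyl at the same carbon.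

Step 8
Reactants: 15 3-(benzyloxy)-2,4-dimethoxyphenol
Product: 16 3-(benzyloxy)-2,4-dimethoxyphenyl trifluoromethanesulfonate
Conditions: Tf2O, pyridine, CH2Cl2, 0 °C
Reagents that add atoms: trifluoromethanesulfonic anhydride, O=S(=O)(OS(=O)(=O)C(F)(F)F)C(F)(F)F
Why: O-Sulfonylation of a phenol; the electron-rich phenol is converted at once into the stable aryl triflate needed for oxidative addition.

Step 9
Reactants: 9 (Z)-2-[4-(benzyloxy)-3,5-dimethoxyphenyl]ethenylboronic acid cis-1,2-dimethylacenaphthylene-1,2-diyl ester; 17 methyllithium; 16 3-(benzyloxy)-2,4-dimethoxyphenyl trifluoromethanesulfonate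
Product: 19 (1S,2S)-1-[3-(benzyloxy)-2,4-dimethoxyphenyl]-1-[4-(benzyloxy)-3,5-dimethoxyphenyl]propan-2-ylboronic acid cis-1,2-dimethylacenaphthylene-1,2-diyl ester, via lithium methyl borate 18 (not isolated)
Conditions: 17 (halide-free, Et2O), THF, −78 to 0 °C; then 16, Pd(OAc)2 (3 mol%), MandyPhos-type ligand 2,2′-bis[(dimethylamino)(phenyl)methyl]-1,1′-bis[bis(4-methoxy-3,5-dimethylphenyl)phosphino]ferrocene (single enantiomer, 3.6 mol%), THF, 60 °C
Reagents that add atoms: methyllithium (17), [Li]C (the C2 methyl)
Why: Methyllithium adds to the trigonal boron of 9 to give the four-coordinate borate 18, whose only carbon group able to migrate besides the alkenyl unit is methyl. Oxidative addition of 16 to zerovalent palladium gives a cationic aryl divalent palladium species that binds the alkene of 18 on one face. This activation triggers a 1,2-shift of methyl from boron to the boron-bearing carbon anti to palladium, forming C2–CH3 and a benzylic C1–Pd bond, and reductive elimination with retention then joins C8a of ring A to C1. The closest known reaction type is the palladium-catalysed enantioselective conjunctive cross-coupling of β-substituted alkenylboron ate complexes of this diol with aryl triflates. No ring is closed. C1 is controlled by the chiral bisphosphine, which selects the alkene face that palladium binds; C2 follows from the anti-periplanar migration, so the Z geometry becomes the (1S,2S) arrangement that is cis in ring B. The step needs the conjunctive path to win over direct transfer of alkenyl or methyl from boron to palladium, which the rigid diol on boron and the halide-free medium are there to secure. Regiochemistry is inherent, since the migrating group can only end on the boron-bearing carbon and palladium therefore on the benzylic one.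

Step 10
Reactants: 19 (1S,2S)-1-[3-(benzyloxy)-2,4-dimethoxyphenyl]-1-[4-(benzyloxy)-3,5-dimethoxyphenyl]propan-2-ylboronic ester of diol 7; 20 ethyl 2,4,6-triisopropylbenzoate
Product: 22 (3R,4S)-4-[3-(benzyloxy)-2,4-dimethoxyphenyl]-4-[4-(benzyloxy)-3,5-dimethoxyphenyl]-3-methylbutan-2-ylboronic acid cis-1,2-dimethylacenaphthylene-1,2-diyl ester (both configurations at C2 of the chain), via boron ate complex 21 (not isolated)
Conditions: 20, s-BuLi, TMEDA, Et2O, −78 °C; then 19, −78 °C to 35 °C
Reagents that add atoms: ethyl 2,4,6-triisopropylbenzoate (20), CCOC(=O)c1c(C(C)C)cc(C(C)C)cc1C(C)C (supplies C3 and its methyl)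
Why: Lithiation–borylation homologation: the α-lithiated benzoate adds to boron and the C2 alkyl group undergoes a 1,2-metallate shift with loss of the hindered carboxylate, with retention at C2 (the descriptor changes from S to R only because the priorities change); the new centre at C3 is uncontrolled and later becomes trigonal.

Step 11
Reactants: 22 (3R,4S)-4,4-diaryl-3-methylbutan-2-ylboronic ester of diol 7; 23 dichloromethane
Product: 26 (3S,4S)-4-[3-(benzyloxy)-2,4-dimethoxyphenyl]-4-[4-(benzyloxy)-3,5-dimethoxyphenyl]-2,3-dimethylbutanal (both configurations at C2 of the chain), via dichloromethyl borate 24 (not isolated), via alpha-chloro boronic ester 25 (not isolated)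
Conditions: 23, n-BuLi, THF, −100 °C; then 22, −100 °C to rt; then NaBO3·4H2O, THF/H2O, rt
Reagents that add atoms: dichloromethane (23), ClCCl (supplies C4); sodium perborate tetrahydrate NaBO3·4H2O, [Na+].[O-]OB=O (the aldehyde oxygen)
Why: Matteson homologation: dichloromethyllithium adds to boron and the C3 alkyl group migrates with loss of chloride; oxidation of the α-chloro boronic ester gives an α-chloro alkoxide that collapses to the aldehyde, so C4 arrives at the required oxidation level without a separate alcohol oxidation.

Step 12
Reactants: 26 (3S,4S)-4-[3-(benzyloxy)-2,4-dimethoxyphenyl]-4-[4-(benzyloxy)-3,5-dimethoxyphenyl]-2,3-dimethylbutanal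
Product: 27 (3S,4S)-4-(3-hydroxy-2,4-dimethoxyphenyl)-4-(4-hydroxy-3,5-dimethoxyphenyl)-2,3-dimethylbutanal (both configurations at C2 of the chain)
Conditions: H2 (1 atm), Pd/C (10%), EtOAc, rt
Reagents that add atoms: none
Why: Hydrogenolysis of the two aryl benzyl ethers under neutral conditions, which should leave the aliphatic aldehyde and the diarylmethine untouched and frees the ring A phenol before any acid meets the aldehyde.

Step 13
Reactants: 27 (3S,4S)-4-(3-hydroxy-2,4-dimethoxyphenyl)-4-(4-hydroxy-3,5-dimethoxyphenyl)-2,3-dimethylbutanal
Product: 29 (7S,8S)-8-(4-hydroxy-3,5-dimethoxyphenyl)-1,3-dimethoxy-6,7-dimethyl-7,8-dihydronaphthalen-2-ol (the target; 1S,2S in lignan numbering), via benzylic alcohol 28 (not isolated)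
Conditions: p-TsOH·H2O (10 mol%), toluene, 40 °C
Reagents that add atoms: none
Why: Friedel–Crafts cyclodehydration (Bradsher type): C4a, para to the free C7 hydroxyl, attacks the protonated aldehyde in a 6-exo-trig closure, and the para-hydroxybenzylic alcohol 28 ionises and loses the C3 proton to give the conjugated C3=C4 alkene; ring C offers only carbons meta to its hydroxyl, and C1 and C2 are not involved.

## Compound list

1 | syringaldehyde (4-hydroxy-3,5-dimethoxybenzaldehyde) | O=Cc1cc(OC)c(O)c(OC)c1 | starting material
2 | benzyl bromide | BrCc1ccccc1 | starting material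
3 | 4-(benzyloxy)-3,5-dimethoxybenzaldehyde | O=Cc1cc(OC)c(OCc2ccccc2)c(OC)c1 | intermediate
4 | dimethyl (1-diazo-2-oxopropyl)phosphonate | CC(=O)C(=[N+]=[N-])P(=O)(OC)OC | starting material
5 | 2-(benzyloxy)-5-ethynyl-1,3-dimethoxybenzene | C#Cc1cc(OC)c(OCc2ccccc2)c(OC)c1 | intermediate
6 | acenaphthoquinone (acenaphthylene-1,2-dione) | O=C1C(=O)c2cccc3cccc1c23 | starting material
7 | cis-1,2-dimethyl-1,2-dihydroacenaphthylene-1,2-diol (meso, 1R,2S) | C[C@]1(O)[C@@](C)(O)c2cccc3cccc1c23 | intermediate
8 | 2-[(Z)-2-[4-(benzyloxy)-3,5-dimethoxyphenyl]ethenyl]-1,3,2-benzodioxaborole | COc1cc(/C=C\B2Oc3ccccc3O2)cc(OC)c1OCc1ccccc1 | intermediate (not isolated)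
9 | (Z)-2-[4-(benzyloxy)-3,5-dimethoxyphenyl]ethenylboronic acid cis-1,2-dimethylacenaphthylene-1,2-diyl ester | COc1cc(/C=C\B2O[C@]3(C)c4cccc5cccc(c45)[C@]3(C)O2)cc(OC)c1OCc1ccccc1 | intermediate
10 | 2,6-dimethoxyphenol | COc1cccc(OC)c1O | starting material
11 | 2-(benzyloxy)-1,3-dimethoxybenzene | COc1cccc(OC)c1OCc1ccccc1 | intermediate
12 | 3-(benzyloxy)-1-bromo-2,4-dimethoxybenzene | COc1ccc(Br)c(OC)c1OCc1ccccc1 | intermediate
13 | [3-(benzyloxy)-2,4-dimethoxyphenyl]lithium | [Li]c1ccc(OC)c(OCc2ccccc2)c1OC | intermediate (not isolated)
14 | dimethyl [3-(benzyloxy)-2,4-dimethoxyphenyl]boronate | COB(OC)c1ccc(OC)c(OCc2ccccc2)c1OC | intermediate (not isolated)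
15 | 3-(benzyloxy)-2,4-dimethoxyphenol | COc1ccc(O)c(OC)c1OCc1ccccc1 | intermediate
16 | 3-(benzyloxy)-2,4-dimethoxyphenyl trifluoromethanesulfonate | COc1ccc(OS(=O)(=O)C(F)(F)F)c(OC)c1OCc1ccccc1 | intermediate
17 | methyllithium | [Li]C | starting material
18 | lithium methyl borate formed from 9 and 17 (Z-alkenyl, methyl and the diol of 7 on boron) | [Li+].COc1cc(/C=C\[B-]2(C)O[C@]3(C)c4cccc5cccc(c45)[C@]3(C)O2)cc(OC)c1OCc1ccccc1 | intermediate (not isolated)
19 | (1S,2S)-1-[3-(benzyloxy)-2,4-dimethoxyphenyl]-1-[4-(benzyloxy)-3,5-dimethoxyphenyl]propan-2-ylboronic acid cis-1,2-dimethylacenaphthylene-1,2-diyl ester | COc1cc([C@H]([C@H](C)B2O[C@]3(C)c4cccc5cccc(c45)[C@]3(C)O2)c2ccc(OC)c(OCc3ccccc3)c2OC)cc(OC)c1OCc1ccccc1 | intermediate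
20 | ethyl 2,4,6-triisopropylbenzoate | CCOC(=O)c1c(C(C)C)cc(C(C)C)cc1C(C)C | starting material
21 | lithium borate from 19 and lithiated 20 ((1S,2S)-alkyl and 1-(2,4,6-triisopropylbenzoyloxy)ethyl on boron) | [Li+].COc1cc([C@H]([C@H](C)[B-]2(C(C)OC(=O)c3c(C(C)C)cc(C(C)C)cc3C(C)C)O[C@]3(C)c4cccc5cccc(c45)[C@]3(C)O2)c2ccc(OC)c(OCc3ccccc3)c2OC)cc(OC)c1OCc1ccccc1 | intermediate (not isolated)
22 | (3R,4S)-4-[3-(benzyloxy)-2,4-dimethoxyphenyl]-4-[4-(benzyloxy)-3,5-dimethoxyphenyl]-3-methylbutan-2-ylboronic acid cis-1,2-dimethylacenaphthylene-1,2-diyl ester (both configurations at C2) | COc1cc([C@H]([C@H](C)C(C)B2O[C@]3(C)c4cccc5cccc(c45)[C@]3(C)O2)c2ccc(OC)c(OCc3ccccc3)c2OC)cc(OC)c1OCc1ccccc1 | intermediate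
23 | dichloromethane | ClCCl | starting material
24 | lithium dichloromethyl borate from 22 ((3R,4S)-alkyl and CHCl2 on boron) | [Li+].COc1cc([C@H]([C@H](C)C(C)[B-]2(C(Cl)Cl)O[C@]3(C)c4cccc5cccc(c45)[C@]3(C)O2)c2ccc(OC)c(OCc3ccccc3)c2OC)cc(OC)c1OCc1ccccc1 | intermediate (not isolated)
25 | (3S,4S)-1-chloro-4-[3-(benzyloxy)-2,4-dimethoxyphenyl]-4-[4-(benzyloxy)-3,5-dimethoxyphenyl]-2,3-dimethylbutylboronic acid cis-1,2-dimethylacenaphthylene-1,2-diyl ester (C1 and C2 uncontrolled) | COc1cc([C@H]([C@H](C)C(C)C(Cl)B2O[C@]3(C)c4cccc5cccc(c45)[C@]3(C)O2)c2ccc(OC)c(OCc3ccccc3)c2OC)cc(OC)c1OCc1ccccc1 | intermediate (not isolated)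
26 | (3S,4S)-4-[3-(benzyloxy)-2,4-dimethoxyphenyl]-4-[4-(benzyloxy)-3,5-dimethoxyphenyl]-2,3-dimethylbutanal (both configurations at C2) | COc1cc([C@H]([C@H](C)C(C)C=O)c2ccc(OC)c(OCc3ccccc3)c2OC)cc(OC)c1OCc1ccccc1 | intermediate
27 | (3S,4S)-4-(3-hydroxy-2,4-dimethoxyphenyl)-4-(4-hydroxy-3,5-dimethoxyphenyl)-2,3-dimethylbutanal (both configurations at C2) | COc1cc([C@H]([C@H](C)C(C)C=O)c2ccc(OC)c(O)c2OC)cc(OC)c1O | intermediate
28 | (7S,8S)-8-(4-hydroxy-3,5-dimethoxyphenyl)-1,3-dimethoxy-6,7-dimethyl-5,6,7,8-tetrahydronaphthalene-2,5-diol (C5 and C6 uncontrolled) | COc1cc([C@H]2c3c(cc(OC)c(O)c3OC)C(O)C(C)[C@H]2C)cc(OC)c1O | intermediate (not isolated)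
29 | (7S,8S)-8-(4-hydroxy-3,5-dimethoxyphenyl)-1,3-dimethoxy-6,7-dimethyl-7,8-dihydronaphthalen-2-ol | COc1cc([C@H]2c3c(cc(OC)c(O)c3OC)C=C(C)[C@H]2C)cc(OC)c1O | target

## Step count and least certain steps

Total: 13 steps. Longest linear sequence: 9 steps (steps 5 to 13, from 10 through 11, 12, 15, 16, 19, 22, 26 and 27 to 29).

**Step 9 (key step).**
- What may go wrong:
  - direct transfer of the alkenyl or methyl group from boron to palladium, giving simple cross-coupling;
  - β-hydride elimination from the benzylic palladium intermediate;
  - slow oxidative addition and reductive elimination with the ortho-substituted, electron-rich triflate;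
  - incomplete face discrimination on a (Z)-β-aryl alkene;
  - sluggish migration of methyl.
- Fallback: it sets out from alkyne 5 and bromide 12 and comes back at aldehyde 26.
  - Alkyne 5 is C-methylated (n-BuLi, MeI) to 2-(benzyloxy)-1,3-dimethoxy-5-(prop-1-yn-1-yl)benzene F1.
  - F1 is semi-hydrogenated (H2, Pd/CaCO3 poisoned with Pb(OAc)2, quinoline) to 2-(benzyloxy)-1,3-dimethoxy-5-[(Z)-prop-1-en-1-yl]benzene F2.
  - A dual copper/palladium-catalysed syn-arylboration of F2 with bis(pinacolato)diboron and 12 then forms C1–C8a and C2–B on one face of an alkene that already carries the C2 methyl. A chiral N-heterocyclic carbene complex of CuCl with NaOt-Bu performs the enantioselective borylcupration, and Pd(OAc)2 with a biaryl dialkylphosphine couples the benzylic copper species. The product is the pinacol ester corresponding to 19, F3.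
  - Steps 10 and 11 run on F3 pass through the pinacol analogue of borate 21 F4, the pinacol analogue of 22 F5, the pinacol analogue of borate 24 F6 and the pinacol analogue of 25 F7, and deliver 26.

**Step 13.**
- What may go wrong:
  - attack of the electrophilic C4 on ring C, at an ortho carbon or at the ipso carbon followed by a shift;
  - acid-induced migration of the new double bond toward C2 with loss of that configuration;
  - intermolecular condensation through quinone-methide-type cations.
- Fallback: it sets out from 27 and comes back at 28, which is then dehydrated to 29. The nucleophile is activated instead of the electrophile. In degassed aqueous methanolic K2CO3 the ring A phenolate adds through its para carbon C4a to the aldehyde (base-mediated phenol–aldehyde hydroxyalkylation of the Lederer–Manasse type). The ring C phenolate has no free ortho or para carbon, and an adduct at its substituted ipso carbon can only revert. A trace of weak acid or gentle warming then dehydrates 28. This fallback makes no compound outside the list (none, F0).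

**Step 10.**
- What may go wrong: slow or reversible ate-complex formation between the bulky lithiated benzoate and the hindered secondary boronic ester, decomposition of the carbenoid before migration, and unexpected behaviour of the acenaphthene diol ester in the 1,2-shift.
- Fallback: it sets out from 19 and comes back at 22, delivering the methyl as a nucleophile instead of on the carbenoid. The small dichloromethyllithium adds to 19 to give the lithium dichloromethyl borate F8, which rearranges to the α-chloro boronic ester F9. MeMgBr then adds to boron to give the bromomagnesium methyl borate F10, and methyl displaces chloride by 1,2-shift to give 22.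

**Step 4.**
- What may go wrong: erosion of the Z geometry (insufficient trans selectivity with an electron-rich arylalkyne, or Z to E isomerisation during ligand exchange) and incomplete exchange of catechol for diol 7.
- Fallback: it sets out from aldehyde 3 and comes back at 9, fixing the geometry in an olefination. A Stork–Zhao Wittig reaction of 3 with (iodomethyl)triphenylphosphonium iodide and NaHMDS gives 2-(benzyloxy)-5-[(Z)-2-iodoethenyl]-1,3-dimethoxybenzene F11. Iodine–lithium exchange (t-BuLi, Et2O, −78 °C) gives the (Z)-alkenyllithium F12, which is trapped with B(OMe)3 as the dimethyl (Z)-alkenylboronate F13. Esterification with diol 7 gives 9.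

## Further compounds

F1 | step 9 | 2-(benzyloxy)-1,3-dimethoxy-5-(prop-1-yn-1-yl)benzene | CC#Cc1cc(OC)c(OCc2ccccc2)c(OC)c1
F2 | step 9 | 2-(benzyloxy)-1,3-dimethoxy-5-[(Z)-prop-1-en-1-yl]benzene | C/C=C\c1cc(OC)c(OCc2ccccc2)c(OC)c1
F3 | step 9 | 2-[(1S,2S)-1-[3-(benzyloxy)-2,4-dimethoxyphenyl]-1-[4-(benzyloxy)-3,5-dimethoxyphenyl]propan-2-yl]-4,4,5,5-tetramethyl-1,3,2-dioxaborolane (pinacol ester corresponding to 19) | COc1cc([C@H]([C@H](C)B2OC(C)(C)C(C)(C)O2)c2ccc(OC)c(OCc3ccccc3)c2OC)cc(OC)c1OCc1ccccc1
F4 | step 9 | lithium borate, pinacol analogue of 21 | [Li+].COc1cc([C@H]([C@H](C)[B-]2(C(C)OC(=O)c3c(C(C)C)cc(C(C)C)cc3C(C)C)OC(C)(C)C(C)(C)O2)c2ccc(OC)c(OCc3ccccc3)c2OC)cc(OC)c1OCc1ccccc1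
F5 | step 9 | 2-[(3R,4S)-4-[3-(benzyloxy)-2,4-dimethoxyphenyl]-4-[4-(benzyloxy)-3,5-dimethoxyphenyl]-3-methylbutan-2-yl]-4,4,5,5-tetramethyl-1,3,2-dioxaborolane (pinacol analogue of 22) | COc1cc([C@H]([C@H](C)C(C)B2OC(C)(C)C(C)(C)O2)c2ccc(OC)c(OCc3ccccc3)c2OC)cc(OC)c1OCc1ccccc1
F6 | step 9 | lithium dichloromethyl borate, pinacol analogue of 24 | [Li+].COc1cc([C@H]([C@H](C)C(C)[B-]2(C(Cl)Cl)OC(C)(C)C(C)(C)O2)c2ccc(OC)c(OCc3ccccc3)c2OC)cc(OC)c1OCc1ccccc1
F7 | step 9 | 2-[(3S,4S)-1-chloro-4-[3-(benzyloxy)-2,4-dimethoxyphenyl]-4-[4-(benzyloxy)-3,5-dimethoxyphenyl]-2,3-dimethylbutyl]-4,4,5,5-tetramethyl-1,3,2-dioxaborolane (pinacol analogue of 25) | COc1cc([C@H]([C@H](C)C(C)C(Cl)B2OC(C)(C)C(C)(C)O2)c2ccc(OC)c(OCc3ccccc3)c2OC)cc(OC)c1OCc1ccccc1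
F0 | step 13 | none | none
F8 | step 10 | lithium dichloromethyl borate from 19 ((1S,2S)-alkyl and CHCl2 on boron, diol of 7) | [Li+].COc1cc([C@H]([C@H](C)[B-]2(C(Cl)Cl)O[C@]3(C)c4cccc5cccc(c45)[C@]3(C)O2)c2ccc(OC)c(OCc3ccccc3)c2OC)cc(OC)c1OCc1ccccc1
F9 | step 10 | (2S,3S)-1-chloro-3-[3-(benzyloxy)-2,4-dimethoxyphenyl]-3-[4-(benzyloxy)-3,5-dimethoxyphenyl]-2-methylpropylboronic acid cis-1,2-dimethylacenaphthylene-1,2-diyl ester (either configuration at C1) | COc1cc([C@H]([C@H](C)C(Cl)B2O[C@]3(C)c4cccc5cccc(c45)[C@]3(C)O2)c2ccc(OC)c(OCc3ccccc3)c2OC)cc(OC)c1OCc1ccccc1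
F10 | step 10 | bromomagnesium methyl borate from F9 | Br[Mg+].COc1cc([C@H]([C@H](C)C(Cl)[B-]2(C)O[C@]3(C)c4cccc5cccc(c45)[C@]3(C)O2)c2ccc(OC)c(OCc3ccccc3)c2OC)cc(OC)c1OCc1ccccc1
F11 | step 4 | 2-(benzyloxy)-5-[(Z)-2-iodoethenyl]-1,3-dimethoxybenzene | COc1cc(/C=C\I)cc(OC)c1OCc1ccccc1
F12 | step 4 | [(Z)-2-[4-(benzyloxy)-3,5-dimethoxyphenyl]ethenyl]lithium | COc1cc(/C=C\[Li])cc(OC)c1OCc1ccccc1
F13 | step 4 | dimethyl [(Z)-2-[4-(benzyloxy)-3,5-dimethoxyphenyl]ethenyl]boronate | COc1cc(/C=C\B(OC)OC)cc(OC)c1OCc1ccccc1
A1 | alternative 1 | methyl cis-4-[3,5-dimethoxy-4-(methylsulfonyloxy)phenyl]-5,7-dimethoxy-3-methyl-6-(methylsulfonyloxy)-1-oxo-1,2,3,4-tetrahydronaphthalene-2-carboxylate | COc1cc([C@H]2c3c(cc(OC)c(OS(C)(=O)=O)c3OC)C(=O)C(C(=O)OC)[C@H]2C)cc(OC)c1OS(C)(=O)=O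
A2 | alternative 1 | dimethyl trans-2-[3,5-dimethoxy-4-(methylsulfonyloxy)phenyl]-3-methylcyclopropane-1,1-dicarboxylate (single enantiomer) | COc1cc([C@H]2[C@H](C)C2(C(=O)OC)C(=O)OC)cc(OC)c1OS(C)(=O)=O
A3 | alternative 1 | 2,6-dimethoxyphenyl methanesulfonate | COc1cccc(OC)c1OS(C)(=O)=O
A4 | alternative 2 | bis(methoxymethyl) ether of the target | COc1cc([C@H]2c3c(cc(OC)c(OCOC)c3OC)C=C(C)[C@H]2C)cc(OC)c1OCOC
A5 | alternative 2 | 2-[3-[3,5-dimethoxy-4-(methoxymethoxy)phenyl]-4,6-dimethoxy-5-(methoxymethoxy)-1,2-dimethyl-2,3-dihydro-1H-inden-1-yl]acetic acid (C2 and C3 of the indane as C2 and C1 of the target; quaternary carbon of either configuration) | COc1cc([C@H]2c3c(cc(OC)c(OCOC)c3OC)C(C)(CC(=O)O)[C@H]2C)cc(OC)c1OCOC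
A6 | alternative 3 | methyl all-cis-4-[3,5-dimethoxy-4-(methoxymethoxy)phenyl]-1-hydroxy-5,7-dimethoxy-6-(methoxymethoxy)-3-methyl-1,2,3,4-tetrahydronaphthalene-2-carboxylate | COc1cc([C@H]2c3c(cc(OC)c(OCOC)c3OC)[C@@H](O)[C@@H](C(=O)OC)[C@H]2C)cc(OC)c1OCOC
A7 | alternative 3 | 2-[[3,5-dimethoxy-4-(methoxymethoxy)phenyl]methyl]-3,5-dimethoxy-4-(methoxymethoxy)benzaldehyde | COc1cc(Cc2c(C=O)cc(OC)c(OCOC)c2OC)cc(OC)c1OCOC
A8 | alternative 3 | methyl (Z)-but-2-enoate | C/C=C\C(=O)OC
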